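**Retrosynthetic overview**
- Last step: hydrogenolysis of seven benzyl ethers from the fully protected dimer.
- Interflavan C4–C8 bond: a 4β-alkoxy upper unit (all three rings and C2/C3 taken from the chiral pool) is ionised and captured by C8 of a protected lower flavan-3-ol; attack anti to the 3-OH gives the 4β (3,4-trans) bond.
- Lower unit, C2 and C3: set together by asymmetric transfer hydrogenation of a configurationally labile racemic flavan-3-one under dynamic kinetic resolution.
- Key C–C bond (C4–C4a of the lower ring C): gold-mediated oxidation of a terminal alkyne gives an α-oxo carbene, i.e. a ketone α-carbon with reversed, electrophilic polarity (enolonium equivalent), which closes the ring onto the ring A carbon. Two carbons that are both natural nucleophiles are joined.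
- Ring order: lower ring C is closed on a preformed ring A ether; the upper rings are bought; the two units are then joined.

Assumption: the four starting materials are catalogue items; racemic intermediates are written without stereodescriptors.

**Route**

Step 1
Reactants: 1 4-(benzyloxy)benzaldehyde; 2 ethynylmagnesium bromide (HC≡CMgBr)
Product: 3 rac-1-[4-(benzyloxy)phenyl]prop-2-yn-1-ol
Conditions: THF, 0 °C → rt; then H2O
Reagents that add atoms: none
Why: Grignard 1,2-addition to the aldehyde; the carbinol centre is racemic, which does not matter because C2 is equilibrated and set in step 4.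

Step 2
Reactants: 3 rac-1-[4-(benzyloxy)phenyl]prop-2-yn-1-ol; 4 3,5-bis(benzyloxy)phenol
Product: 5 rac-1,3-bis(benzyloxy)-5-({1-[4-(benzyloxy)phenyl]prop-2-yn-1-yl}oxy)benzene
Conditions: PPh3, DIAD, toluene, 0 °C → rt
Reagents that add atoms: none
Why: Mitsunobu etherification alkylates the phenol on oxygen (acidic conditions would C-alkylate this electron-rich ring); the stereochemical course is irrelevant for a racemate.

Step 3
Reactants: 5 rac-1,3-bis(benzyloxy)-5-({1-[4-(benzyloxy)phenyl]prop-2-yn-1-yl}oxy)benzene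
Product: 7 rac-5,7-bis(benzyloxy)-2-[4-(benzyloxy)phenyl]chroman-3-one, via α-oxo gold carbene 6 (not isolated)
Conditions: (Me4tBuXPhos)AuNTf2 (5 mol %; Me4tBuXPhos = di-tert-butyl(2',4',6'-triisopropyl-3,4,5,6-tetramethylbiphenyl-2-yl)phosphane), 2,6-dichloropyridine N-oxide (1.5 equiv), ClCH2CH2Cl, rt
Reagents that add atoms: 2,6-dichloropyridine N-oxide, [O-][n+]1c(Cl)cccc1Cl
Why: Gold-catalysed alkyne oxidation/cyclisation of an aryl propargyl ether to a chroman-3-one: the N-oxide adds to the gold-bound terminal alkyne at the internal carbon and N–O cleavage leaves carbene 6, whose former alkyne terminus is a ketone α-carbon of reversed (electrophilic, enolonium-like) polarity that is captured by the doubly O-activated ortho carbon of ring A (both ortho positions are equivalent, so one regioisomer) to close ring C at C4–C4a; no stereocentre is set and C2 stays racemic.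

Step 4
Reactants: 7 rac-5,7-bis(benzyloxy)-2-[4-(benzyloxy)phenyl]chroman-3-one
Product: 8 (2R,3R)-5,7-bis(benzyloxy)-2-[4-(benzyloxy)phenyl]chroman-3-ol (5,7,4'-tri-O-benzyl-(−)-epiafzelechin)
Conditions: RuCl[(R,R)-TsDPEN](p-cymene) (2 mol %), HCO2H/Et3N (1:2), DMF, 40 °C, argon
Reagents that add atoms: none
Why: Proposed new method: Noyori–Ikariya asymmetric transfer hydrogenation run as a dynamic kinetic resolution, the closest known reaction type being ATH–DKR of α-substituted β-tetralones and of isoflavanones; C2–H (α-keto, benzylic, α-aryloxy) epimerises by reversible enolisation in the amine-rich formate medium, the Ru–H adds anti to the 2-aryl group (2,3-cis, as LiBH(s-Bu)3 does on flavan-3-ones), and the (R,R)-ligand, with the C2 side in the aryl-recognition site, is expected to select the 3R carbinol, so 2R and 3R are both set here.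

Step 5
Reactants: 9 (−)-epicatechin
Product: 10 5,7,3',4'-tetra-O-benzyl-(−)-epicatechin
Conditions: BnBr (4.4 equiv), K2CO3, DMF, 0 °C → rt
Reagents that add atoms: benzyl bromide, BrCc1ccccc1
Why: Williamson etherification of the four phenols; carbonate does not deprotonate the 3-OH, which stays free, and C2/C3 are untouched.

Step 6
Reactants: 10 5,7,3',4'-tetra-O-benzyl-(−)-epicatechin
Product: 12 (2R,3R,4S)-5,7-bis(benzyloxy)-2-[3,4-bis(benzyloxy)phenyl]-4-(2-ethoxyethoxy)chroman-3-ol, via flavan-4-ylium hydroquinonate ion pair 11 (not isolated)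
Conditions: DDQ (2 equiv), 2-ethoxyethanol (5 equiv), CH2Cl2, rt
Reagents that add atoms: 2-ethoxyethanol, CCOCCO
Why: DDQ benzylic oxidation: hydride abstraction from C4 gives the cation, stabilised by the 5- and 7-alkoxy groups of ring A and paired with the hydroquinone monoanion formed from DDQ (11), and the alcohol captures it anti to the 3-OH, which sets the 4β (3,4-trans) ether.

Step 7
Reactants: 12 (2R,3R,4S)-5,7-bis(benzyloxy)-2-[3,4-bis(benzyloxy)phenyl]-4-(2-ethoxyethoxy)chroman-3-ol; 8 (2R,3R)-5,7-bis(benzyloxy)-2-[4-(benzyloxy)phenyl]chroman-3-ol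
Product: 14 hepta-O-benzyl-epicatechin-(4β→8)-epiafzelechin, via flavan-4-ylium triflate ion pair 13 (not isolated)
Conditions: TMSOTf (0.1 equiv), CH2Cl2, −78 °C; 8 in 2.5-fold excess (surplus recovered)
Reagents that add atoms: none
Why: Lewis-acid-mediated Friedel–Crafts arylation (interflavan coupling): TMSOTf silylates the chelating 2-ethoxyethoxy group, which leaves to give the flavan-4-yl cation as its triflate ion pair 13, and C8 of 8, the most nucleophilic and accessible ring A position of a 5,7-di-O-benzyl flavan, attacks anti to the 3-OH, setting C4 as 4R (4β, 3,4-trans); the acid released is returned to TMSOTf by the silyl ether of 2-ethoxyethanol, and the excess nucleophile suppresses oligomers.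

Step 8
Reactants: 14 hepta-O-benzyl-epicatechin-(4β→8)-epiafzelechin
Product: 15 (−)-epicatechin-(4β→8)-(−)-epiafzelechin (CNP0299023.1)
Conditions: H2 (1 atm), Pd(OH)2/C, THF/MeOH/H2O, rt
Reagents that add atoms: none
Why: Hydrogenolysis of the seven benzyl ethers under neutral conditions, which leaves the acid-labile interflavan bond and all five stereocentres untouched.

**Compound list**

1 | 4-(benzyloxy)benzaldehyde | O=Cc1ccc(OCc2ccccc2)cc1 | starting material
2 | ethynylmagnesium bromide | C#C[Mg]Br | starting material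
3 | rac-1-[4-(benzyloxy)phenyl]prop-2-yn-1-ol | C#CC(O)c1ccc(OCc2ccccc2)cc1 | intermediate
4 | 3,5-bis(benzyloxy)phenol | Oc1cc(OCc2ccccc2)cc(OCc2ccccc2)c1 | starting material
5 | rac-1,3-bis(benzyloxy)-5-({1-[4-(benzyloxy)phenyl]prop-2-yn-1-yl}oxy)benzene | C#CC(Oc1cc(OCc2ccccc2)cc(OCc2ccccc2)c1)c1ccc(OCc2ccccc2)cc1 | intermediate
6 | α-oxo gold carbene from 5, [(Me4tBuXPhos)Au=CH–C(=O)–CH(OAr)Ar']NTf2 (not isolated) | O=C(C=[Au][P+](C(C)(C)C)(C(C)(C)C)c1c(C)c(C)c(C)c(C)c1-c1c(C(C)C)cc(C(C)C)cc1C(C)C)C(Oc1cc(OCc2ccccc2)cc(OCc2ccccc2)c1)c1ccc(OCc2ccccc2)cc1.[N-](S(=O)(=O)C(F)(F)F)S(=O)(=O)C(F)(F)F | intermediate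
7 | rac-5,7-bis(benzyloxy)-2-[4-(benzyloxy)phenyl]chroman-3-one | O=C1Cc2c(OCc3ccccc3)cc(OCc3ccccc3)cc2OC1c1ccc(OCc2ccccc2)cc1 | intermediate
8 | (2R,3R)-5,7-bis(benzyloxy)-2-[4-(benzyloxy)phenyl]chroman-3-ol | C(Oc1ccc([C@H]2Oc3cc(OCc4ccccc4)cc(OCc4ccccc4)c3C[C@H]2O)cc1)c1ccccc1 | intermediate
9 | (−)-epicatechin, (2R,3R) | Oc1ccc([C@H]2Oc3cc(O)cc(O)c3C[C@H]2O)cc1O | starting material
10 | 5,7,3',4'-tetra-O-benzyl-(−)-epicatechin, (2R,3R) | C(Oc1ccc([C@H]2Oc3cc(OCc4ccccc4)cc(OCc4ccccc4)c3C[C@H]2O)cc1OCc1ccccc1)c1ccccc1 | intermediate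
11 | (2R,3R)-5,7-bis(benzyloxy)-2-[3,4-bis(benzyloxy)phenyl]-3-hydroxychroman-4-ylium 2,3-dichloro-5,6-dicyano-4-hydroxyphenolate, the C4 cation of 10 as its ion pair from DDQ (not isolated) | C(Oc1ccc([C@H]2Oc3cc(OCc4ccccc4)cc(OCc4ccccc4)c3[CH+][C@H]2O)cc1OCc1ccccc1)c1ccccc1.[O-]c1c(Cl)c(Cl)c(O)c(C#N)c1C#N | intermediate
12 | (2R,3R,4S)-5,7-bis(benzyloxy)-2-[3,4-bis(benzyloxy)phenyl]-4-(2-ethoxyethoxy)chroman-3-ol (4β ether) | C(Oc1ccc([C@H]2Oc3cc(OCc4ccccc4)cc(OCc4ccccc4)c3[C@H](OCCOCC)[C@H]2O)cc1OCc1ccccc1)c1ccccc1 | intermediate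
13 | (2R,3R)-5,7-bis(benzyloxy)-2-[3,4-bis(benzyloxy)phenyl]-3-hydroxychroman-4-ylium trifluoromethanesulfonate, the C4 cation from 12 as its triflate ion pair (not isolated) | C(Oc1ccc([C@H]2Oc3cc(OCc4ccccc4)cc(OCc4ccccc4)c3[CH+][C@H]2O)cc1OCc1ccccc1)c1ccccc1.[O-]S(=O)(=O)C(F)(F)F | intermediate
14 | hepta-O-benzyl-epicatechin-(4β→8)-epiafzelechin, upper (2R,3R,4R), lower (2R,3R) | C(c1ccccc1)Oc1ccc([C@H]2Oc3c(c(OCc4ccccc4)cc(OCc4ccccc4)c3[C@H]3c4c(OCc5ccccc5)cc(OCc5ccccc5)cc4O[C@H](c4ccc(OCc5ccccc5)c(OCc5ccccc5)c4)[C@@H]3O)C[C@H]2O)cc1 | intermediate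
15 | (2R,3R)-8-[(2R,3R,4R)-2-(3,4-dihydroxyphenyl)-3,5,7-trihydroxychroman-4-yl]-2-(4-hydroxyphenyl)chroman-3,5,7-triol | Oc1ccc([C@H]2Oc3c(c(O)cc(O)c3[C@H]3c4c(O)cc(O)cc4O[C@H](c4ccc(O)c(O)c4)[C@@H]3O)C[C@H]2O)cc1 | target

**Totals**
Total step count: 8. Longest linear sequence: 6 steps (steps 1, 2, 3, 4, 7, 8).

**Three steps most likely to fail**

Step 3 (gold oxidation/ring closure). The electron-rich ring A can cyclise directly onto the gold-bound alkyne before oxidation, and the doubly benzylic propargylic C–O bond can ionise. The fallback sets out from 5 and makes that competing pathway the route. Ph3PAuNTf2 in CH2Cl2 without oxidant gives the hydroarylation product rac-5,7-bis(benzyloxy)-2-[4-(benzyloxy)phenyl]-2H-chromene F1. Epoxidation with DMDO in acetone at −20 °C gives rac-5,7-bis(benzyloxy)-2-[4-(benzyloxy)phenyl]-3,4-epoxychroman F2. Catalytic ZnI2 then triggers a Meinwald rearrangement (C4–O ionisation assisted by ring A, 1,2-hydride shift from C3), and the sequence comes back to the route at 7.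

Step 4 (transfer hydrogenation with dynamic kinetic resolution). C2 epimerisation may be slower than reduction, or the enantioselectivity on this non-aryl ketone may be low or of the opposite sense. Any (2S,3S) alcohol that survives would in any case give a diastereomeric dimer in step 7, separable by chromatography. The fallback sets out from 7: LiBH(s-Bu)3 in THF at −78 °C gives the racemic cis alcohol rac-(2R*,3R*)-5,7-bis(benzyloxy)-2-[4-(benzyloxy)phenyl]chroman-3-ol F3. Burkholderia cepacia lipase with vinyl acetate in MTBE is expected (Kazlauskas rule, C2 side as the large group) to acylate the 3R enantiomer, giving (2R,3R)-5,7-bis(benzyloxy)-2-[4-(benzyloxy)phenyl]chroman-3-yl acetate F4, which is separated from the unreacted (2S,3S) half of F3. K2CO3 in MeOH cleaves the acetate and the sequence comes back at 8.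

Step 2 (Mitsunobu etherification). The activated alcohol carries a 4-alkoxyphenyl group and may ionise, leading to C-alkylation of the phenol. The fallback sets out from 3: methyl chloroformate and pyridine give rac-1-[4-(benzyloxy)phenyl]prop-2-yn-1-yl methyl carbonate F5. A copper-catalysed propargylic substitution (Cu(MeCN)4PF6, i-Pr2NEt, CH2Cl2, 0 °C) with phenol 4 then delivers the ether by O-attack on the copper allenylidene, and the sequence comes back at 5.

**Further compounds**
F1 | step 3 | rac-5,7-bis(benzyloxy)-2-[4-(benzyloxy)phenyl]-2H-chromene | C1(c2ccc(OCc3ccccc3)cc2)Oc2cc(OCc3ccccc3)cc(OCc3ccccc3)c2C=C1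
F2 | step 3 | rac-5,7-bis(benzyloxy)-2-[4-(benzyloxy)phenyl]-3,4-epoxychroman (epoxide configuration inconsequential) | C1(Oc2cc(OCc3ccccc3)cc(OCc3ccccc3)c2C2OC12)c1ccc(OCc2ccccc2)cc1
F3 | step 4 | rac-(2R*,3R*)-5,7-bis(benzyloxy)-2-[4-(benzyloxy)phenyl]chroman-3-ol (both enantiomers written) | C(Oc1ccc([C@H]2Oc3cc(OCc4ccccc4)cc(OCc4ccccc4)c3C[C@H]2O)cc1)c1ccccc1.C(Oc1ccc([C@@H]2Oc3cc(OCc4ccccc4)cc(OCc4ccccc4)c3C[C@@H]2O)cc1)c1ccccc1
F4 | step 4 | (2R,3R)-5,7-bis(benzyloxy)-2-[4-(benzyloxy)phenyl]chroman-3-yl acetate | C(Oc1ccc([C@H]2Oc3cc(OCc4ccccc4)cc(OCc4ccccc4)c3C[C@H]2OC(C)=O)cc1)c1ccccc1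
F5 | step 2 | rac-1-[4-(benzyloxy)phenyl]prop-2-yn-1-yl methyl carbonate | C#CC(OC(=O)OC)c1ccc(OCc2ccccc2)cc1
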